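**Plan**

- Numbering: C7 is the benzylic carbinol carbon, C8 the aryloxy methine, C9 the CH2OH carbon; ring A is the 3,4,5-trimethoxyphenyl ring, ring B the 4-allyl-2,6-dimethoxyphenyl ring.
- Retrosynthesis: the C9 alcohol is taken back to an ethyl ester, then the C8–O(ring B) bond and the C7–C8 bond are cut in one operation.
- Enabling feature: C8 carries both the ring B ether oxygen and the bond to C7, so it can enter as the carbene carbon of a diazoacetate that joins a phenol O–H and an aldehyde C=O.
- Forward: methoxyeugenol, ethyl diazoacetate and 3,4,5-trimethoxybenzaldehyde are joined at C8 in one flask (acyclic chain, no ring is formed), then the ester is reduced to the C9 alcohol.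
- Stereochemistry: both centres (7R,8R, threo) are set in the coupling, C7 by the chiral Lewis acid from Zr(OtBu)4 and (R)-BINOL that holds the aldehyde, C8 by the syn topicity of the ylide addition; the reduction does not touch them.

Key step: step 1

Assumption: the sense of induction of the Zr(OtBu)4/BINOL Lewis acid is not established for these three partners; (R)-BINOL is written as the ligand taken to give the (2S,3R) ester, and (S)-BINOL would be used if the first experiment shows the opposite sense.

**Step 1**
Reactants: 1 4-allyl-2,6-dimethoxyphenol (methoxyeugenol); 2 ethyl diazoacetate; 3 3,4,5-trimethoxybenzaldehyde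
Product: 6 ethyl (2S,3R)-2-(4-allyl-2,6-dimethoxyphenoxy)-3-hydroxy-3-(3,4,5-trimethoxyphenyl)propanoate, via rhodium carbenoid 4 (not isolated), via protic oxonium ylide 5 (not isolated)
Conditions: Zr(OtBu)4 (15 mol%) and (R)-BINOL (30 mol%) premixed in CH2Cl2, rt, 1 h, volatiles (tBuOH) removed; then Rh2(OAc)4 (2 mol%), 1 (1.0 equiv), 3 (1.5 equiv), 4 Å MS, CH2Cl2, 0 °C; 2 (1.5 equiv) in CH2Cl2 added by syringe pump over 4 h
Reagents that add atoms: none
Why: Proposed new method: Rh2(OAc)4 (divalent rhodium) takes N2 out of 2 to give the electrophilic carbenoid 4, the phenol oxygen of 1 adds to it to give the protic oxonium ylide 5 (a rhodium-associated enol), and 5 adds through carbon to aldehyde 3 activated on the tetravalent zirconium centre of the Zr(OtBu)4/(R)-BINOL complex before its O–H proton can shift to carbon, so the C8–O(ring B) and C7–C8 bonds form in one flask and no ring is closed. The closest known reaction type is the Rh2(OAc)4 and Zr(OtBu)4/BINOL co-catalysed three-component aldol-type trapping, by aldehydes, of oxonium ylides made from aryldiazoacetates and alcohols; the acceptor-only diazo ester, the phenol as O–H partner and the electron-rich aldehyde lie outside it. C7 is controlled by the binaphtholate ligand on zirconium, which shields one face of the bound carbonyl group, and C8 by the relative topicity of the same bond formation: in an open transition state in which the ylide O–H hydrogen-bonds to the carbonyl oxygen, the two oxygens are synclinal and the ester and ring A are antiperiplanar, which is the syn (threo) arrangement and, with the right ligand antipode, (2S,3R). The step needs chemoselectivity of 4 for the O–H group over the allyl alkene, the arene and the aldehyde oxygen, which the more nucleophilic phenol oxygen, the blocked ortho and para positions of ring B and the zirconium-bound carbonyl lone pair should secure, and it needs aldol capture to outrun the 1,2-proton shift, for which 2 is added slowly to an excess of activated 3 under strictly dry conditions.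

**Step 2**
Reactants: 6 ethyl (2S,3R)-2-(4-allyl-2,6-dimethoxyphenoxy)-3-hydroxy-3-(3,4,5-trimethoxyphenyl)propanoate
Product: 7 (1R,2R)-2-(4-allyl-2,6-dimethoxyphenoxy)-1-(3,4,5-trimethoxyphenyl)propane-1,3-diol
Conditions: LiBH4 (2 equiv), THF, 0 °C to rt; then H2O
Reagents that add atoms: none
Why: Ester reduction with LiBH4 should convert the α-aryloxy-activated ethyl ester into the C9 primary alcohol at low temperature, while the weakly basic borohydride leaves the allyl alkene, the aryl ethers and both stereocentres as they are (the C8 descriptor changes from S to R only because the substituent priorities change).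

**Compound list**

1 | 4-allyl-2,6-dimethoxyphenol (methoxyeugenol) | C=CCc1cc(OC)c(O)c(OC)c1 | starting material
2 | ethyl diazoacetate | CCOC(=O)C=[N+]=[N-] | starting material
3 | 3,4,5-trimethoxybenzaldehyde | COc1cc(C=O)cc(OC)c1OC | starting material
4 | rhodium carbenoid Rh2(OAc)4=CHCO2Et (acetate bridges drawn monodentate in the SMILES) | CCOC(=O)C=[Rh](OC(C)=O)(OC(C)=O)[Rh](OC(C)=O)OC(C)=O | intermediate
5 | protic oxonium ylide from 4 and phenol 1, ethyl 2-[(4-allyl-2,6-dimethoxyphenyl)oxonio]acetate ylide (free form of the rhodium-associated enol) | C=CCc1cc(OC)c([OH+][CH-]C(=O)OCC)c(OC)c1 | intermediate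
6 | ethyl (2S,3R)-2-(4-allyl-2,6-dimethoxyphenoxy)-3-hydroxy-3-(3,4,5-trimethoxyphenyl)propanoate | C=CCc1cc(OC)c(O[C@H](C(=O)OCC)[C@H](O)c2cc(OC)c(OC)c(OC)c2)c(OC)c1 | intermediate
7 | (1R,2R)-2-(4-allyl-2,6-dimethoxyphenoxy)-1-(3,4,5-trimethoxyphenyl)propane-1,3-diol (7R,8R, threo) | C=CCc1cc(OC)c(O[C@H](CO)[C@H](O)c2cc(OC)c(OC)c(OC)c2)c(OC)c1 | target

**Step count and risks**

Total steps: 2. Longest linear sequence: 2 steps (three commercial components joined in step 1).

The route has only two steps, so both are listed; step 1 stands twice because two separate processes can defeat it and each needs its own remedy.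

1. Step 1 (proposed new method), loss of the three-component pathway. The ylide 5 may shift its proton to carbon before it meets the aldehyde, which would give only O–H insertion. The carbenoid 4 may instead cyclopropanate the allyl group or be taken up by the aldehyde oxygen. The diazo ester may add directly to the zirconium-activated aldehyde, and the phenol may displace binaphtholate from zirconium. Fallback with known chemistry (Evans glycolate aldol), setting out from phenol 1 and coming back at target 7: Williamson etherification of 1 with bromoacetic acid (NaOH, H2O, 90 °C, then HCl) should give (4-allyl-2,6-dimethoxyphenoxy)acetic acid F1. PivCl and Et3N in THF at −20 °C turn it into the pivalic mixed anhydride F2, which is not isolated and acylates (S)-4-benzyloxazolidin-2-one in the presence of LiCl to give the imide (S)-3-[2-(4-allyl-2,6-dimethoxyphenoxy)acetyl]-4-benzyloxazolidin-2-one F3. Enolisation with Bu2BOTf and iPr2NEt in CH2Cl2 at −78 °C and addition of aldehyde 3 (to 0 °C) should give the (2S,3R) syn aldol adduct F4, both centres now being set by the auxiliary through the (Z)-boron enolate and a chair transition state. LiBH4 in THF with one equivalent of water at 0 °C removes the auxiliary reductively and gives 7 directly.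

2. Step 1 (proposed new method), poor stereocontrol. Facial selectivity at the zirconium-bound aldehyde may be low, or the syn preference of the open transition state may be weak, so that 6 is formed as a mixture of stereoisomers. Fallback with known chemistry (dynamic kinetic resolution by asymmetric transfer hydrogenation), setting out from 6 as the stereoisomer mixture and coming back at 6 as the single isomer: Dess–Martin periodinane in CH2Cl2 oxidises the C7 carbinol to the β-keto ester ethyl 2-(4-allyl-2,6-dimethoxyphenoxy)-3-oxo-3-(3,4,5-trimethoxyphenyl)propanoate F5, whose C8 centre epimerises freely through the enol. RuCl(p-cymene)[(S,S)-TsDPEN] with HCO2H/Et3N (5:2) in CH2Cl2 at 30 °C should then reduce the ketone while C8 equilibrates, giving the syn α-aryloxy-β-hydroxy ester. The (S,S) ligand is the antipode that the aryl ketone model predicts for 3R, which returns (2S,3R)-6.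

3. Step 2, side reactions of the free β-hydroxy ester under hydride. The C7 alkoxide may fragment by retro-aldol cleavage, C8 may epimerise before the ester is consumed, or borane-type species released from the borohydride may hydroborate the allyl group. Fallback, setting out from 6 and coming back at 7: TBSOTf and 2,6-lutidine in CH2Cl2 at 0 °C give the silyl ether ethyl (2S,3R)-2-(4-allyl-2,6-dimethoxyphenoxy)-3-[(tert-butyldimethylsilyl)oxy]-3-(3,4,5-trimethoxyphenyl)propanoate F6, in which no alkoxide can form. iBu2AlH (DIBAL-H) in CH2Cl2 at −78 to 0 °C reduces the ester to the primary alcohol (2R,3R)-2-(4-allyl-2,6-dimethoxyphenoxy)-3-[(tert-butyldimethylsilyl)oxy]-3-(3,4,5-trimethoxyphenyl)propan-1-ol F7 without a boron hydride present. Bu4NF in THF then removes the silyl group to give 7.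

**Further compounds**

F1 | step 1 | (4-allyl-2,6-dimethoxyphenoxy)acetic acid | C=CCc1cc(OC)c(OCC(=O)O)c(OC)c1
F2 | step 1 | (4-allyl-2,6-dimethoxyphenoxy)acetic pivalic anhydride | C=CCc1cc(OC)c(OCC(=O)OC(=O)C(C)(C)C)c(OC)c1
F3 | step 1 | (S)-3-[2-(4-allyl-2,6-dimethoxyphenoxy)acetyl]-4-benzyloxazolidin-2-one | C=CCc1cc(OC)c(OCC(=O)N2[C@@H](Cc3ccccc3)COC2=O)c(OC)c1
F4 | step 1 | (S)-3-[(2S,3R)-2-(4-allyl-2,6-dimethoxyphenoxy)-3-hydroxy-3-(3,4,5-trimethoxyphenyl)propanoyl]-4-benzyloxazolidin-2-one | C=CCc1cc(OC)c(O[C@H](C(=O)N3[C@@H](Cc4ccccc4)COC3=O)[C@H](O)c2cc(OC)c(OC)c(OC)c2)c(OC)c1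
F5 | step 1 | ethyl 2-(4-allyl-2,6-dimethoxyphenoxy)-3-oxo-3-(3,4,5-trimethoxyphenyl)propanoate (C2 configurationally labile) | C=CCc1cc(OC)c(OC(C(=O)OCC)C(=O)c2cc(OC)c(OC)c(OC)c2)c(OC)c1
F6 | step 2 | ethyl (2S,3R)-2-(4-allyl-2,6-dimethoxyphenoxy)-3-[(tert-butyldimethylsilyl)oxy]-3-(3,4,5-trimethoxyphenyl)propanoate | C=CCc1cc(OC)c(O[C@H](C(=O)OCC)[C@H](O[Si](C)(C)C(C)(C)C)c2cc(OC)c(OC)c(OC)c2)c(OC)c1
F7 | step 2 | (2R,3R)-2-(4-allyl-2,6-dimethoxyphenoxy)-3-[(tert-butyldimethylsilyl)oxy]-3-(3,4,5-trimethoxyphenyl)propan-1-ol | C=CCc1cc(OC)c(O[C@H](CO)[C@H](O[Si](C)(C)C(C)(C)C)c2cc(OC)c(OC)c(OC)c2)c(OC)c1
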